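4 questions stand on the north flask, and the examination opens with the one beneath the others: what is the state of this flask at the asked time?

| flask | starting material | reagent | second substrate | protic impurity | temperature | remark | time |
|---|---|---|---|---|---|---|---|
| north | 1 mM | 2 mM | 0.50 mM | 0.050 mM | 40 °C | the very flask that is asked about, followed so far |  |
| south | 1 mM | 2 mM | 1 mM | 0.050 mM | 46 °C | run made earlier |  |
| flask | 1.0 mM | 2.00 mM | 0.500 mM | 0.0500 mM | 40 °C |  | 30 min |

| run | time / min | target / % | starting material / % |
|---|---|---|---|
| north | 1.33 | 13.6 | 46.6 |
| north | 2.50 | 11.7 | 39.2 |
| north | 5.00 | 9.9 | 32.2 |
| north | 10.0 | 9.4 | 28.8 |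
| north | 20.0 | 9.3 | 28.4 |
| south | 0.417 | 11.6 | 46.7 |
| south | 1.00 | 8.4 | 35.4 |
| south | 2.00 | 7.2 | 29.1 |
| south | 3.00 | 6.4 | 26.1 |
| south | 4.00 | 6.4 | 25.5 |

(each reading ± 0.3 percentage points)

* target, in percent of the starting material first charged, at 30 min
* what to do for the largest gain in target; "none" if nothing gains more than 2 percentage points (blue / violet / amber / red / none)
* target present, with what was taken out counted in, in percent of the starting material first charged, after blue
* target present, with what was taken out counted in, in percent of the starting material first charged, after violet

- blue: change nothing and wait 30 min more
- violet: at 30 min raise the temperature by 15 K, then wait 30 min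
- amber: at 30 min take out 90 % of the target then present, then wait 30 min
- red: at 30 min add reagent, 100 % of the amount charged, then wait 30 min

- target that was removed still counts
- on the list of suspects stand: second substrate + protic impurity -> quenched substrate; starting material + second substrate -> cross product; target <-> isomer of the product; second substrate + reagent -> second product; starting material + reagent <-> target
- additions bring no volume worth counting

Is the north flask still moving? Barely: starting material falls 3.4 percentage points from 5.00 min to 10.0 min, then 0.4 points up to 20.0 min, and each reading carries a scatter of 0.3 points. So the net rate has drifted towards zero, and I commit to target staying near its last reading, 9.3 %.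

What describes that rest? The ratio c(target)/c(starting material), here 0.327, taken per unit of free reagent: the apparent association constant, c(target)/(c(starting material)·c(reagent)).

But free reagent was never measured. How do you get it? By a balance. Starting material that ends in cross product takes no reagent, while second substrate that ends in second product takes one. I assume an even split of second substrate between these routes and ignore the protic impurity. The two terms then cancel, reagent lost equals starting material lost, and c(reagent) is 1.28 mM. The constant reads 0.255 /mM.

What does it say of amber in the north flask? Removal leaves starting material and free reagent in place, so the ratio calls target back. Holding c(reagent) fixed and refilling from starting material and the target left behind, target returns to 7.24 %, or 15.6 % counted. This is my figure.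

The forecast says 9.3 % now, amber as best, 9.3 % after blue and 8.4 % after violet. Its amber figure is 16 to 17 %, above mine, since it holds that “the isomer and SM refill target”.

The north flask gives 9.22 % at 30 min, and amber is best with a gain of 7.3 points, against 2.6 points for red. Blue gives 9.22 % and violet 7.63 %.

    second substrate + protic impurity → quenched substrate (k = 86.0 /M/s, Ea = 37.0 kJ/mol)
    starting material + second substrate → cross product (k = 29.0 /M/s, Ea = 44.0 kJ/mol)
    target ⇌ isomer of the product (K = 4.40, k = 0.0180 /s, Ea = 86.0 kJ/mol, ΔH = 6.00 kJ/mol)
    second substrate + reagent → second product (k = 14.0 /M/s, Ea = 39.0 kJ/mol)
    starting material + reagent ⇌ target (K = 260 /M, k = 9.30 /M/s, Ea = 37.0 kJ/mol, ΔH = −22.0 kJ/mol)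
    (constants at 40 °C)

In the north flask, with second substrate at 0 % of its charge, the relaxation half-lives of binding, 0.231 min, and of target with its isomer, 0.523 min, are both short against 30 min, and target still stands at 9.22 % at 300 min. Used forward in the north flask, with 28.4 % of starting material and 1.25 mM of free reagent at 30 min, the constant read earlier, 0.255 /mM, gives 9.05 % target.

In a neighbour flask, the same but charged with 2.5 mM of starting material, 41.8 % of that stands unbound at 30 min beside 0.756 mM of free reagent, and the constant gives 8.06 % target. The computed value is 8.22 %.

All runs are calculated from invented constants, noise included.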